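## Analysis of the target

The target is an isoflavanone: a chroman-4-one (ring A benzo-fused to the dihydropyranone ring C) that carries ring B at C3. Ring A has one free phenol at C7. Ring B is pentasubstituted, with hydroxyls at C2' and C3', a methoxy group at C4' and a 2-methylbut-3-en-2-yl group at C5', whose quaternary carbon sits ortho to the methoxy group. The only stereocentre is C3 (S, checked against the SMILES); it is tertiary, benzylic and α to the C4 ketone, so it epimerises through the enol under base and, more slowly, under acid. The sensitive groups are the catechol (oxidation), the monosubstituted alkene (no hydrogenolysis, no hydroboration), the β-aryloxy ketone O1–C2–C3–C4 (β-elimination) and the 2'-hydroxyl facing the C4 carbonyl (acid-induced cyclodehydration to a benzofuran). The difficulty lies in delivering a labile α-aryl ketone as one enantiomer with three free phenols, and in building ring B with three differentiated oxygens next to a tert-alkyl group. The plan rests on C4: it is a carbonyl carbon with only two carbon neighbours, C4a of ring A and C3, so once O1–C2 links the two halves it can be supplied as carbon monoxide between a C4a–Br bond and a C3 carbanion. The lability of C3 is used twice: an ester makes C3 nucleophilic for the ring closure, and after its removal C3 is set by dynamic kinetic resolution.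

## Retrosynthetic reasoning

**23 from 22.** The three phenols are released last from the tris(methoxymethyl) ether 22. Acetal ethers are chosen because every step before the end is basic, thermal or palladium-mediated, and because hydrogenolysis is excluded by the alkene. The forward step must cleave three acetals without enolising C3.

**22 from 21 from 20.** No skeletal bond is cut. The (3S)-ketone 22 is traced to the cis-(3S,4S)-alcohol 21 and this to the racemic ketone 20. Because C3 of 20 epimerises readily, a catalyst that reduces one enantiomer faster converts the whole racemate into one cis alcohol; the C4 carbinol is then oxidised back. The gain is that all earlier chemistry can be run racemic.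

**20 from 18.** A methoxycarbonyl group is added at C3. It gives C3 the acidity needed for the ring closure and is removed by dealkoxycarbonylation. The forward step must cleave a hindered, non-enolisable β-keto ester without retro-Claisen opening, which points to halide attack on the ester methyl group rather than hydroxide.

**18 from 16 and 10.** The bonds C4–C4a and C4–C3 are cut, leaving carbon monoxide 10 and bromo ester 16. C4 is cut out because it is the only ring C carbon whose two skeletal bonds can be formed in one catalytic event from stable partners. O1–C2 is left intact so that capture of the acyl metal species is intramolecular and six-membered. The forward reaction has to carbonylate before it arylates and has to close the ring before the β-aryloxy ester enolate fragments.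

**16 from 11 and 15.** O1–C2 is cut as a conjugate addition of phenol 15 to acrylate 11. This places the oxygen on the terminal carbon without any leaving group and creates the acidic C3–H in the same step.

**11 from 9 and 10, 9 from 7.** The ester carbon of 11 is removed as a second molecule of 10, leaving enol triflate 9, made from methyl ketone 7. The acetyl group already holds C3 and C2, so no one-carbon homologation under acidic conditions is needed.

**7 from 6, 4, 3, 1 and 2.** O-Demethylation leads to phenol 6. Its tert-allyl group ortho to the hydroxyl is the retron of an aromatic Claisen rearrangement of prenyl ether 4, which delivers the allyl unit with transposition to the only free ortho carbon. Ether 4 comes from 3, and 3 from 1 and prenyl bromide 2, because the hydroxyl para to the acetyl group of 1 is the most acidic and is alkylated alone.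

**15 from 14, 13 and 12.** The bromine is introduced after the two oxygens have been differentiated. In 13 the acetal ether directs bromination to its para position, which is ortho to the benzoate-masked oxygen of 12, so the regiochemistry follows from directing effects and not from a selective monoprotection.

## Alternatives that were turned down

**Alternative 1: ring switch of a benzodioxine enol acetal.**
- Disconnection: C2–C3. The precursor would be the (Z)-4-arylidene-4H-1,3-benzodioxine A2, in which O1–C2 and the C4 oxygen are held as a methylene acetal of an enol.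
- Forward key step: an alkylaluminium chloride would ionise the acetal to an aluminium enolate and a tethered aryloxymethyl cation, which recombine at carbon to give the racemic tris-silyl isoflavanone A1.
- For: the ketone is formed directly, without an activating ester or a gas, and the enolate appears only as a tight ion pair, so β-elimination is not a concern.
- Against: the rearrangement is established for enol acetals whose cationic fragment is substituted and well stabilised. Here the cation is an unsubstituted aryloxymethyl cation whose oxygen lone pair is shared with ring A, so ionisation in the required sense is less favourable. A2 needs a stereodefined arylidenation of a lactone carbonyl with a hindered aryl group, which is not routine. The Lewis acid forces silyl ethers in place of acetal ethers on the catechol.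
- Comparison: A1 is still racemic and needs the same resolution and reoxidation as 20. It is stronger in saving the dealkoxycarbonylation step and in allowing buffered fluoride for the final deprotection. The chosen route offers a ring closure of a known catalytic type and a precursor made by simple addition chemistry.

**Alternative 2: phenol–enal annulation through a vinyl ortho-quinone methide.**
- Disconnection: C4–C4a and O1–C2 together, from phenol A4 and 2-arylacrolein A5.
- Forward key step: an arylboronic acid templates ortho attack of A4 on the aldehyde of A5; fragmentation and oxa-6π electrocyclisation give the isoflav-3-ene A3.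
- For: it is the most convergent of the four, needs no halogen or transition metal, and ring A is used almost as bought.
- Against: A3 has no oxygen at C4 and an sp2 C3. Bringing C3=C4 to the ketone needs hydroboration and oxidation, and the monosubstituted alkene of the tert-allyl group is the more reactive alkene towards boranes. The annulation needs 1,2-attack on the aldehyde, whereas A5 has an unsubstituted β-carbon that invites conjugate addition and polymerisation. The usual acidic, hot conditions endanger the acetal ethers, and A4 has two ortho positions.
- Comparison: stronger in convergence and brevity up to the bicyclic skeleton. The chosen route delivers C4 at the ketone oxidation level and never has to discriminate between two alkenes.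

**Alternative 3: aldol-set stereocentre and palladium-catalysed O1–C8a closure.**
- Disconnection: O1–C8a. The bromo alcohol A7 would carry both stereocentres from an aldol reaction.
- Forward key step: palladium with a bulky biaryl di-tert-butylphosphine and a carbonate base would couple the primary hydroxyl with the aryl bromide to give the trans-4-silyloxyisoflavan A6.
- For: C3 is fixed early under reagent control and is not α to a carbonyl until the end. Intramolecular aryl ether formation from a primary alcohol is well established, and no enolate that could fragment is involved.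
- Against: the sequence is longer (arylacetic acid derivative of ring B, controller on and off, silylation, desilylation, oxidation). The chiral controller is stoichiometric. β-Hydride elimination of the palladium alkoxide competes with C–O bond formation. After oxidation the same labile α-aryl ketone has to survive the same final deprotection, so the end-game risk is not removed.
- Comparison: as strong or stronger in the reliability of the ring closure and in stereocontrol that does not depend on a dynamic resolution. The chosen route offers a shorter sequence, racemic chemistry until a single catalytic asymmetric step, and use of carbon monoxide as a one-carbon building block.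

Key step: step 11

Remark on the chemistry: the (S,S)-configured ruthenium catalyst is assumed to deliver hydride to C4 of 20 in the sense usual for aryl alkyl ketones (4S carbinol); if the opposite sense is found, the (R,R)-catalyst is used.

ArB denotes the 4-methoxy-2,3-bis(methoxymethoxy)-5-(2-methylbut-3-en-2-yl)phenyl group of ring B.

## Route

**Step 1**
Reactants: 1 1-(2,3,4-trihydroxyphenyl)ethanone; 2 1-bromo-3-methylbut-2-ene (prenyl bromide)
Product: 3 1-[2,3-dihydroxy-4-(3-methylbut-2-enyloxy)phenyl]ethanone
Conditions: 2 (1.05 equiv), NaHCO3, DMF, 40 °C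
Reagents that add atoms: none
Why: Williamson ether synthesis under weak-base control; the 4-OH is para to the acetyl group and the most acidic phenol, while the 2-OH is hydrogen-bonded to the carbonyl, so hydrogencarbonate should ionise and alkylate O4 only.

**Step 2**
Reactants: 3 1-[2,3-dihydroxy-4-(3-methylbut-2-enyloxy)phenyl]ethanone
Product: 4 1-[2,3-bis(methoxymethoxy)-4-(3-methylbut-2-enyloxy)phenyl]ethanone
Conditions: MOMCl, NaH, DMF, 0 °C to rt
Reagents that add atoms: chloromethyl methyl ether (COCCl)
Why: Protection of both phenols as methoxymethyl ethers through their sodium phenoxides; NaH is used because the 2-OH is chelated to the ketone, and the acetal ethers withstand all later basic, thermal and palladium-mediated steps.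

**Step 3**
Reactants: 4 1-[2,3-bis(methoxymethoxy)-4-(3-methylbut-2-enyloxy)phenyl]ethanone
Product: 6 1-[4-hydroxy-2,3-bis(methoxymethoxy)-5-(2-methylbut-3-en-2-yl)phenyl]ethanone, via cyclohexadienone 5 (not isolated)
Conditions: PhNEt2, 190 °C, sealed tube
Reagents that add atoms: none
Why: Aromatic Claisen rearrangement; the [3,3]-sigmatropic shift moves the allyl unit with allylic transposition to C5, the only ortho carbon bearing hydrogen, so the new bond is made to the tertiary carbon, and dienone 5 tautomerises to the phenol. Migration towards the oxygen-bearing ortho carbon can only revert.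

**Step 4**
Reactants: 6 1-[4-hydroxy-2,3-bis(methoxymethoxy)-5-(2-methylbut-3-en-2-yl)phenyl]ethanone
Product: 7 1-(ArB)ethanone
Conditions: MeI, K2CO3, DMF, rt
Reagents that add atoms: iodomethane (CI)
Why: Williamson O-methylation of the hindered but acidic para-acyl phenol; carbonate does not enolise the methyl ketone.

**Step 5**
Reactants: 7 1-(ArB)ethanone
Product: 9 1-(ArB)ethenyl trifluoromethanesulfonate, via potassium enolate 8 (not isolated)
Conditions: KN(SiMe3)2, THF, −78 °C; then PhNTf2, −78 to 0 °C
Reagents that add atoms: N-phenylbis(trifluoromethanesulfonimide) (O=S(=O)(N(c1ccccc1)S(=O)(=O)C(F)(F)F)C(F)(F)F)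
Why: Kinetic deprotonation at the only enolisable position and O-sulfonylation of enolate 8 should give the terminal enol triflate; the electron-rich product is taken on without long storage.

**Step 6**
Reactants: 9 1-(ArB)ethenyl trifluoromethanesulfonate; 10 carbon monoxide
Product: 11 methyl 2-(ArB)prop-2-enoate
Conditions: Pd(OAc)2 (5 mol %), PPh3 (10 mol %), Et3N, MeOH–DMF, CO 1 atm, rt to 40 °C
Reagents that add atoms: methanol (CO)
Why: Palladium-catalysed alkoxycarbonylation of an enol triflate (oxidative addition, CO insertion, methanolysis) should give the 2-arylacrylate under near-neutral conditions that leave the acetal ethers and the isolated alkene alone.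

**Step 7**
Reactants: 12 3-hydroxyphenyl benzoate
Product: 13 3-(methoxymethoxy)phenyl benzoate
Conditions: MOMCl, i-Pr2NEt, CH2Cl2, 0 °C to rt
Reagents that add atoms: chloromethyl methyl ether (COCCl)
Why: Methoxymethyl protection of the free phenol under amine base; the benzoate keeps the oxygen that will become O1 masked and weakly donating.

**Step 8**
Reactants: 13 3-(methoxymethoxy)phenyl benzoate
Product: 14 2-bromo-5-(methoxymethoxy)phenyl benzoate
Conditions: NBS, MeCN, 0 °C to rt
Reagents that add atoms: N-bromosuccinimide (O=C1CCC(=O)N1Br)
Why: Electrophilic aromatic bromination controlled by the stronger donor; the acetal ether directs para, which is the position ortho to the benzoate, so bromine should enter at the future C4a.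

**Step 9**
Reactants: 14 2-bromo-5-(methoxymethoxy)phenyl benzoate
Product: 15 2-bromo-5-(methoxymethoxy)phenol
Conditions: K2CO3 (cat.), MeOH, rt
Reagents that add atoms: none
Why: Base-catalysed methanolysis (transesterification) of the aryl benzoate frees the phenol ortho to bromine; the acetal ether and the aryl bromide are inert.

**Step 10**
Reactants: 11 methyl 2-(ArB)prop-2-enoate; 15 2-bromo-5-(methoxymethoxy)phenol
Product: 16 racemic methyl 3-[2-bromo-5-(methoxymethoxy)phenoxy]-2-(ArB)propanoate
Conditions: 15 (1.3 equiv), Cs2CO3 (0.2 equiv), MeCN, rt to 40 °C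
Reagents that add atoms: none
Why: Base-catalysed oxa-Michael addition of the phenoxide of 15 to the 2-arylacrylate forms O1–C2 and leaves C3 as an acidic CH; catalytic base, moderate temperature and excess phenol keep the reversible addition on the product side, and C3 is formed racemic.

**Step 11**
Reactants: 16 racemic methyl 3-[2-bromo-5-(methoxymethoxy)phenoxy]-2-(ArB)propanoate; 10 carbon monoxide
Product: 18 racemic methyl 3-(ArB)-7-(methoxymethoxy)-4-oxochromane-3-carboxylate, via aroylpalladium bromide 17 (not isolated)
Conditions: Pd(OAc)2 (5 mol %), Xantphos (7.5 mol %), K3PO4 (2 equiv), toluene, CO 5 bar, 85 °C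
Reagents that add atoms: none
Why: Zerovalent palladium formed from Pd(OAc)2 and Xantphos inserts into the C4a–Br bond of 16, and CO insertion gives the aroylpalladium bromide 17, in which palladium is divalent. Phosphate removes the C3 proton, which is acidified by the ester and ring B, the enolate binds palladium through carbon, and reductive elimination forms C4–C3, so that CO becomes C4 between C4a and C3. The closest known reaction type is the palladium-catalysed carbonylative α-arylation of enolates, including its intramolecular form in which a tethered enolate traps an acylpalladium species. Ring C closes in a 6-exo-trig sense, the enolate carbon attacking the acyl carbon whose oxygen stays outside the ring; attack through the enolate oxygen would need an eight-membered ring and is not expected. C3 becomes a quaternary stereocentre formed as the racemate without control, which does not matter because the ester is removed in the next step. Carbonylation has to precede direct enolate arylation, which would give a five-membered ring; CO pressure and the wide bite angle of Xantphos, which favours CO insertion and acyl reductive elimination, should secure this. Ring closure also has to outrun base-induced loss of the phenoxide by retro-oxa-Michael reaction; a sparingly soluble phosphate in toluene keeps the free enolate concentration low, the O1–C2 tether makes capture intramolecular, and the product has no α-hydrogen and cannot re-enter enolate chemistry.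

**Step 12**
Reactants: 18 racemic methyl 3-(ArB)-7-(methoxymethoxy)-4-oxochromane-3-carboxylate
Product: 20 racemic 3-(ArB)-7-(methoxymethoxy)chroman-4-one, via lithium carboxylate 19 (not isolated)
Conditions: LiCl, H2O, DMSO, 130 °C
Reagents that add atoms: none
Why: Krapcho dealkoxycarbonylation; chloride attacks the ester methyl group in an SN2 reaction, the β-keto carboxylate 19 loses CO2 and the enolate is protonated by water. The neutral conditions spare the acetal ethers and avoid retro-Claisen opening.

**Step 13**
Reactants: 20 racemic 3-(ArB)-7-(methoxymethoxy)chroman-4-one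
Product: 21 (3S,4S)-3-(ArB)-7-(methoxymethoxy)chroman-4-ol (cis)
Conditions: RuCl(p-cymene)[(S,S)-TsDPEN] (2 mol %), HCO2H–Et3N, EtOAc, 40 °C
Reagents that add atoms: none
Why: Asymmetric transfer hydrogenation with dynamic kinetic resolution; Et3N racemises C3 of 20 through the enol, the catalyst reduces the (3S)-ketone faster and delivers hydride to C4 from the face opposite the C3 aryl group. C4 (S) is set by the catalyst as for other aryl ketones, C3 (S) by the cis preference, and the ruthenium hydride does not reduce the isolated alkene.

**Step 14**
Reactants: 21 (3S,4S)-3-(ArB)-7-(methoxymethoxy)chroman-4-ol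
Product: 22 (3S)-3-(ArB)-7-(methoxymethoxy)chroman-4-one
Conditions: Dess–Martin periodinane, CH2Cl2, 0 °C to rt
Reagents that add atoms: none
Why: Dess–Martin oxidation of the benzylic secondary alcohol under neutral to weakly acidic conditions returns the ketone; no base is added, so the C3 stereocentre, again α to a carbonyl, should not epimerise, and the protected phenols are not oxidised.

**Step 15**
Reactants: 22 (3S)-3-(ArB)-7-(methoxymethoxy)chroman-4-one
Product: 23 (3S)-3-[2,3-dihydroxy-4-methoxy-5-(2-methylbut-3-en-2-yl)phenyl]-7-hydroxychroman-4-one
Conditions: ZnBr2, n-PrSH, CH2Cl2, 0 °C; then pH 7 buffer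
Reagents that add atoms: none
Why: Lewis acid-assisted thiolysis of the three methoxymethyl acetals; ZnBr2 activates each acetal and the thiol takes over the methoxymethyl group as a monothioacetal within a short time at 0 °C. Protic acid and heat, which would enolise C3 or dehydrate the 2'-hydroxy ketone, are avoided, and the methyl ether and the alkene are left untouched.

## Compound list

1 | 1-(2,3,4-trihydroxyphenyl)ethanone | CC(=O)c1ccc(O)c(O)c1O | starting material
2 | 1-bromo-3-methylbut-2-ene | CC(C)=CCBr | starting material
3 | 1-[2,3-dihydroxy-4-(3-methylbut-2-enyloxy)phenyl]ethanone | CC(=O)c1ccc(OCC=C(C)C)c(O)c1O | intermediate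
4 | 1-[2,3-bis(methoxymethoxy)-4-(3-methylbut-2-enyloxy)phenyl]ethanone | CC(=O)c1ccc(OCC=C(C)C)c(OCOC)c1OCOC | intermediate
5 | 4-acetyl-2,3-bis(methoxymethoxy)-6-(2-methylbut-3-en-2-yl)cyclohexa-2,4-dien-1-one (racemic, not isolated) | CC(=O)C1=CC(C(C)(C)C=C)C(=O)C(OCOC)=C1OCOC | intermediate
6 | 1-[4-hydroxy-2,3-bis(methoxymethoxy)-5-(2-methylbut-3-en-2-yl)phenyl]ethanone | CC(=O)c1cc(C(C)(C)C=C)c(O)c(OCOC)c1OCOC | intermediate
7 | 1-[4-methoxy-2,3-bis(methoxymethoxy)-5-(2-methylbut-3-en-2-yl)phenyl]ethanone | CC(=O)c1cc(C(C)(C)C=C)c(OC)c(OCOC)c1OCOC | intermediate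
8 | potassium 1-[4-methoxy-2,3-bis(methoxymethoxy)-5-(2-methylbut-3-en-2-yl)phenyl]ethenolate (not isolated) | [K+].[O-]C(=C)c1cc(C(C)(C)C=C)c(OC)c(OCOC)c1OCOC | intermediate
9 | 1-[4-methoxy-2,3-bis(methoxymethoxy)-5-(2-methylbut-3-en-2-yl)phenyl]ethenyl trifluoromethanesulfonate | C=C(OS(=O)(=O)C(F)(F)F)c1cc(C(C)(C)C=C)c(OC)c(OCOC)c1OCOC | intermediate
10 | carbon monoxide | [C-]#[O+] | starting material
11 | methyl 2-[4-methoxy-2,3-bis(methoxymethoxy)-5-(2-methylbut-3-en-2-yl)phenyl]prop-2-enoate | C=C(C(=O)OC)c1cc(C(C)(C)C=C)c(OC)c(OCOC)c1OCOC | intermediate
12 | 3-hydroxyphenyl benzoate | O=C(Oc1cccc(O)c1)c1ccccc1 | starting material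
13 | 3-(methoxymethoxy)phenyl benzoate | COCOc1cccc(OC(=O)c2ccccc2)c1 | intermediate
14 | 2-bromo-5-(methoxymethoxy)phenyl benzoate | COCOc1ccc(Br)c(OC(=O)c2ccccc2)c1 | intermediate
15 | 2-bromo-5-(methoxymethoxy)phenol | COCOc1ccc(Br)c(O)c1 | intermediate
16 | racemic methyl 3-[2-bromo-5-(methoxymethoxy)phenoxy]-2-[4-methoxy-2,3-bis(methoxymethoxy)-5-(2-methylbut-3-en-2-yl)phenyl]propanoate | COC(=O)C(COc1cc(OCOC)ccc1Br)c1cc(C(C)(C)C=C)c(OC)c(OCOC)c1OCOC | intermediate
17 | aroylpalladium bromide of 16 after CO insertion, divalent palladium carrying Xantphos (ligand written as a separate component, P–Pd bonds not drawn; not isolated) | COC(=O)C(COc1cc(OCOC)ccc1C(=O)[Pd]Br)c1cc(C(C)(C)C=C)c(OC)c(OCOC)c1OCOC.CC1(C)c2cccc(P(c3ccccc3)c3ccccc3)c2Oc2c(P(c3ccccc3)c3ccccc3)cccc21 | intermediate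
18 | racemic methyl 3-[4-methoxy-2,3-bis(methoxymethoxy)-5-(2-methylbut-3-en-2-yl)phenyl]-7-(methoxymethoxy)-4-oxochromane-3-carboxylate | COC(=O)C1(c2cc(C(C)(C)C=C)c(OC)c(OCOC)c2OCOC)COc2cc(OCOC)ccc2C1=O | intermediate
19 | racemic lithium 3-[4-methoxy-2,3-bis(methoxymethoxy)-5-(2-methylbut-3-en-2-yl)phenyl]-7-(methoxymethoxy)-4-oxochromane-3-carboxylate (not isolated) | [Li+].[O-]C(=O)C1(c2cc(C(C)(C)C=C)c(OC)c(OCOC)c2OCOC)COc2cc(OCOC)ccc2C1=O | intermediate
20 | racemic 3-[4-methoxy-2,3-bis(methoxymethoxy)-5-(2-methylbut-3-en-2-yl)phenyl]-7-(methoxymethoxy)chroman-4-one | C=CC(C)(C)c1cc(C2COc3cc(OCOC)ccc3C2=O)c(OCOC)c(OCOC)c1OC | intermediate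
21 | (3S,4S)-3-[4-methoxy-2,3-bis(methoxymethoxy)-5-(2-methylbut-3-en-2-yl)phenyl]-7-(methoxymethoxy)chroman-4-ol | C=CC(C)(C)c1cc([C@H]2COc3cc(OCOC)ccc3[C@H]2O)c(OCOC)c(OCOC)c1OC | intermediate
22 | (3S)-3-[4-methoxy-2,3-bis(methoxymethoxy)-5-(2-methylbut-3-en-2-yl)phenyl]-7-(methoxymethoxy)chroman-4-one | C=CC(C)(C)c1cc([C@H]2COc3cc(OCOC)ccc3C2=O)c(OCOC)c(OCOC)c1OC | intermediate
23 | (3S)-3-[2,3-dihydroxy-4-methoxy-5-(2-methylbut-3-en-2-yl)phenyl]-7-hydroxychroman-4-one | C=CC(C)(C)c1cc([C@H]2COc3cc(O)ccc3C2=O)c(O)c(O)c1OC | target

## Step count and least certain steps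

Total step count: 15. Longest linear sequence: 12 (steps 1–6 and 10–15); steps 7–9 form the ring A branch.

**Step 11 (key step).**
- Risk: base-induced fragmentation of 16 by retro-oxa-Michael reaction before palladium has inserted. The released phenoxide would then capture the acylpalladium species intermolecularly, and the acrylate would polymerise. Direct enolate arylation without CO uptake and slow enolisation under the weak base are further risks.
- Fallback: it sets out from 14 and 9 and returns at 20, so it also bypasses steps 6, 10 and 12. Benzoate 14 is borylated (PdCl2(dppf), KOAc, bis(pinacolato)diboron, dioxane, 85 °C) to 5-(methoxymethoxy)-2-(4,4,5,5-tetramethyl-1,3,2-dioxaborolan-2-yl)phenyl benzoate F1. A carbonylative Suzuki–Miyaura coupling of F1 with enol triflate 9 under CO 10 (PdCl2(dppf), K2CO3, anisole, 80 °C) gives the aryl vinyl ketone 5-(methoxymethoxy)-2-[2-(ArB)prop-2-enoyl]phenyl benzoate F2. K2CO3 in MeOH removes the benzoate, and the phenoxide closes ring C by 6-endo oxa-Michael addition to give 20. Carbon monoxide still becomes C4, but no ester enolate is involved.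

**Step 3 (Claisen rearrangement).**
- Risk: thermal follow-up reactions of the ortho-(tert-allyl)phenol, namely isomerisation of the side chain by the abnormal Claisen pathway, ring closure of the phenol onto the alkene and loss of the prenyl group.
- Fallback: it sets out from 1 and returns at 7. Selective O4-methylation (MeI, Li2CO3, DMF) gives 1-(2,3-dihydroxy-4-methoxyphenyl)ethanone F3. Bromination at C5, which is para to the 2-OH, ortho to the methoxy group and meta to the acetyl group (Br2, NaOAc, AcOH, 0 °C), gives 1-(5-bromo-2,3-dihydroxy-4-methoxyphenyl)ethanone F4. Protection (MOMCl, NaH, DMF) gives 1-[5-bromo-4-methoxy-2,3-bis(methoxymethoxy)phenyl]ethanone F5. A Suzuki–Miyaura coupling of F5 with pinacol (3-methylbut-2-enyl)boronate (Pd(OAc)2, a dialkylbiarylphosphine chosen for the branched product, K3PO4, aqueous THF) installs the tert-allyl group and gives 7.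

**Step 13 (transfer hydrogenation with dynamic kinetic resolution).**
- Risk: slow reduction of the hindered ketone with its ortho-substituted C3 aryl group, racemisation at C3 that does not keep pace with reduction, and incomplete cis selectivity.
- Fallback: it sets out from 20 and returns at 22, bypassing 21. The potassium enolate of 20 (KN(SiMe3)2, THF, −78 °C) is O-acylated with allyl chloroformate to allyl 3-(ArB)-7-(methoxymethoxy)-2H-chromen-4-yl carbonate F6. A palladium-catalysed decarboxylative asymmetric protonation (Pd2(dba)3, a tert-butyl phosphinooxazoline ligand of the enantiomeric series that gives the 3S ketone, Meldrum's acid as proton donor, dioxane, rt) sets C3 directly at the ketone oxidation level.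

**Step 15 (final deprotection).**
- Risk: loss of configuration at C3 by Lewis acid-promoted enolisation, acid-induced cyclodehydration of the 2'-hydroxy ketone, or incomplete cleavage of the hindered acetal ethers.
- Fallback: it sets out from 20 and returns at 23. The acetal ethers are removed at the racemic stage (ZnBr2, n-PrSH, CH2Cl2), where enolisation is harmless, to give racemic 3-[2,3-dihydroxy-4-methoxy-5-(2-methylbut-3-en-2-yl)phenyl]-7-hydroxychroman-4-one F7. Silylation (TBSCl, imidazole, DMF) gives the racemic tris(tert-butyldimethylsilyl) ether F8. The transfer hydrogenation of step 13 gives the (3S,4S)-alcohol tris(tert-butyldimethylsilyl) ether F9, and Dess–Martin oxidation gives the (3S)-ketone tris(tert-butyldimethylsilyl) ether F10. Buffered fluoride (HF·pyridine, pyridine–THF, 0 °C) then releases 23 under conditions that are neither basic nor strongly acidic.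

## Further compounds

F1 | step 11 | 5-(methoxymethoxy)-2-(4,4,5,5-tetramethyl-1,3,2-dioxaborolan-2-yl)phenyl benzoate | COCOc1ccc(B2OC(C)(C)C(C)(C)O2)c(OC(=O)c2ccccc2)c1
F2 | step 11 | 5-(methoxymethoxy)-2-{2-[4-methoxy-2,3-bis(methoxymethoxy)-5-(2-methylbut-3-en-2-yl)phenyl]prop-2-enoyl}phenyl benzoate | C=C(C(=O)c1ccc(OCOC)cc1OC(=O)c1ccccc1)c1cc(C(C)(C)C=C)c(OC)c(OCOC)c1OCOC
F3 | step 3 | 1-(2,3-dihydroxy-4-methoxyphenyl)ethanone | CC(=O)c1ccc(OC)c(O)c1O
F4 | step 3 | 1-(5-bromo-2,3-dihydroxy-4-methoxyphenyl)ethanone | CC(=O)c1cc(Br)c(OC)c(O)c1O
F5 | step 3 | 1-[5-bromo-4-methoxy-2,3-bis(methoxymethoxy)phenyl]ethanone | CC(=O)c1cc(Br)c(OC)c(OCOC)c1OCOC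
F6 | step 13 | allyl 3-[4-methoxy-2,3-bis(methoxymethoxy)-5-(2-methylbut-3-en-2-yl)phenyl]-7-(methoxymethoxy)-2H-chromen-4-yl carbonate | C=CCOC(=O)OC1=C(c2cc(C(C)(C)C=C)c(OC)c(OCOC)c2OCOC)COc2cc(OCOC)ccc21
F7 | step 15 | racemic 3-[2,3-dihydroxy-4-methoxy-5-(2-methylbut-3-en-2-yl)phenyl]-7-hydroxychroman-4-one | C=CC(C)(C)c1cc(C2COc3cc(O)ccc3C2=O)c(O)c(O)c1OC
F8 | step 15 | racemic 3-[2,3-bis(tert-butyldimethylsilyloxy)-4-methoxy-5-(2-methylbut-3-en-2-yl)phenyl]-7-(tert-butyldimethylsilyloxy)chroman-4-one | C=CC(C)(C)c1cc(C2COc3cc(O[Si](C)(C)C(C)(C)C)ccc3C2=O)c(O[Si](C)(C)C(C)(C)C)c(O[Si](C)(C)C(C)(C)C)c1OC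
F9 | step 15 | (3S,4S)-3-[2,3-bis(tert-butyldimethylsilyloxy)-4-methoxy-5-(2-methylbut-3-en-2-yl)phenyl]-7-(tert-butyldimethylsilyloxy)chroman-4-ol | C=CC(C)(C)c1cc([C@H]2COc3cc(O[Si](C)(C)C(C)(C)C)ccc3[C@H]2O)c(O[Si](C)(C)C(C)(C)C)c(O[Si](C)(C)C(C)(C)C)c1OC
F10 | step 15 | (3S)-3-[2,3-bis(tert-butyldimethylsilyloxy)-4-methoxy-5-(2-methylbut-3-en-2-yl)phenyl]-7-(tert-butyldimethylsilyloxy)chroman-4-one | C=CC(C)(C)c1cc([C@H]2COc3cc(O[Si](C)(C)C(C)(C)C)ccc3C2=O)c(O[Si](C)(C)C(C)(C)C)c(O[Si](C)(C)C(C)(C)C)c1OC
A1 | alternative 1 | racemic 3-[2,3-bis(tert-butyldimethylsilyloxy)-4-methoxy-5-(2-methylbut-3-en-2-yl)phenyl]-7-(tert-butyldimethylsilyloxy)chroman-4-one | C=CC(C)(C)c1cc(C2COc3cc(O[Si](C)(C)C(C)(C)C)ccc3C2=O)c(O[Si](C)(C)C(C)(C)C)c(O[Si](C)(C)C(C)(C)C)c1OC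
A2 | alternative 1 | (Z)-4-[2,3-bis(tert-butyldimethylsilyloxy)-4-methoxy-5-(2-methylbut-3-en-2-yl)benzylidene]-7-(tert-butyldimethylsilyloxy)-4H-1,3-benzodioxine | C=CC(C)(C)c1cc(/C=C2\OCOc3cc(O[Si](C)(C)C(C)(C)C)ccc32)c(O[Si](C)(C)C(C)(C)C)c(O[Si](C)(C)C(C)(C)C)c1OC
A3 | alternative 2 | 7-(methoxymethoxy)-3-[4-methoxy-2,3-bis(methoxymethoxy)-5-(2-methylbut-3-en-2-yl)phenyl]-2H-chromene | C=CC(C)(C)c1cc(C2=Cc3ccc(OCOC)cc3OC2)c(OCOC)c(OCOC)c1OC
A4 | alternative 2 | 3-(methoxymethoxy)phenol | COCOc1cccc(O)c1
A5 | alternative 2 | 2-[4-methoxy-2,3-bis(methoxymethoxy)-5-(2-methylbut-3-en-2-yl)phenyl]prop-2-enal | C=C(C=O)c1cc(C(C)(C)C=C)c(OC)c(OCOC)c1OCOC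
A6 | alternative 3 | (3S,4R)-3-[4-methoxy-2,3-bis(methoxymethoxy)-5-(2-methylbut-3-en-2-yl)phenyl]-7-(methoxymethoxy)-4-(triisopropylsilyloxy)chroman (trans) | C=CC(C)(C)c1cc([C@H]2COc3cc(OCOC)ccc3[C@@H]2O[Si](C(C)C)(C(C)C)C(C)C)c(OCOC)c(OCOC)c1OC
A7 | alternative 3 | 3-[2-bromo-4-(methoxymethoxy)phenyl]-2-[4-methoxy-2,3-bis(methoxymethoxy)-5-(2-methylbut-3-en-2-yl)phenyl]-3-(triisopropylsilyloxy)propan-1-ol, the stereoisomer that closes to A6 | C=CC(C)(C)c1cc([C@@H](CO)[C@@H](O[Si](C(C)C)(C(C)C)C(C)C)c2ccc(OCOC)cc2Br)c(OCOC)c(OCOC)c1OC
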